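**Strategy.** The route rests on disconnecting the two C4–C4a aryl–carbon bonds of the 3,3''-biflavanone while each C4 carbonyl is held as the internal carbon of a vinyl group. A twofold intramolecular Heck reaction then closes both pyran rings (ring C of each flavan unit) in one operation. It exploits the fact that C2–C3–C3''–C2'' is an anti,anti β-aryloxy ketone (aldol-type) array, which can open or epimerise at C3 only once C4 and C4'' are carbonyls. The precursor is a C2-symmetric 1,4-bis(4-methoxyphenyl)-2,3-divinylbutane-1,4-diyl bis(2-bromoaryl) ether. Its four stereocentres come from one catalytic double allylboration, its aryl ethers from fluoride displacement on a regiochemically unambiguous arene.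

Key step: step 8

Assumption: (S)-TRIP, (S)-3,3'-bis(2,4,6-triisopropylphenyl)-1,1'-binaphthyl-2,2'-diyl hydrogen phosphate, is taken to direct the allyl unit to the Si face of 4-methoxybenzaldehyde by analogy with crotylboration of benzaldehyde; should the sense prove opposite, the enantiomeric acid is used with no other change.

Step 1
Reactants: 1 dimethyl (2E,4E)-hexa-2,4-dienedioate (dimethyl trans,trans-muconate)
Product: 2 (2E,4E)-hexa-2,4-diene-1,6-diol
Conditions: (Me2CHCH2)2AlH (4.5 equiv), CH2Cl2, −78 → 0 °C; aq. KNaC4H4O6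
Reagents that add atoms: none
Why: Aluminium hydride reduction of a conjugated diester proceeds by 1,2-addition at low temperature, so both esters should go to the allylic alcohols without touching the E,E-diene.

Step 2
Reactants: 2 (2E,4E)-hexa-2,4-diene-1,6-diol
Product: 3 (2E,4E)-hexa-2,4-diene-1,6-diyl diacetate
Conditions: Ac2O (2.5 equiv), DMAP (cat.), pyridine, 0 °C → rt
Reagents that add atoms: acetic anhydride, CC(=O)OC(C)=O
Why: DMAP-catalysed acylation of the two primary allylic alcohols (nucleophilic acyl substitution, one acetyl per hydroxyl) installs the leaving groups that zerovalent palladium needs in the next step.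

Step 3
Reactants: 3 (2E,4E)-hexa-2,4-diene-1,6-diyl diacetate; 4 bis(pinacolato)diboron
Product: 5 (2E,4E)-1,6-bis(4,4,5,5-tetramethyl-1,3,2-dioxaborolan-2-yl)hexa-2,4-diene
Conditions: 4 (2.2 equiv), Pd2(dba)3 (2.5 mol %), DMSO, 50 °C
Reagents that add atoms: bis(pinacolato)diboron (second equivalent of 4), CC1(C)OB(B2OC(C)(C)C(C)(C)O2)OC1(C)C
Why: Miyaura-type palladium-catalysed borylation of allylic acetates, in which zerovalent palladium ionises each acetate to a π-allyl complex, the acetate ligand activates one molecule of the diboron for transmetalation, and C–B reductive elimination at the unsubstituted terminus should give the linear boronate and keep the conjugated E,E-diene.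

Step 4
Reactants: 5 (2E,4E)-1,6-bis(4,4,5,5-tetramethyl-1,3,2-dioxaborolan-2-yl)hexa-2,4-diene; 6 4-methoxybenzaldehyde
Product: 9 (1S,2R,3R,4S)-1,4-bis(4-methoxyphenyl)-2,3-divinylbutane-1,4-diol, via mono-adduct allylboronate 7 (not isolated), via bis(borate) ester 8 (not isolated)
Conditions: 6 (2.4 equiv), (S)-TRIP (10 mol %), toluene, −30 → 0 °C; aq. NaHCO3
Reagents that add atoms: 4-methoxybenzaldehyde (second equivalent of 6), COc1ccc(C=O)cc1
Why: Chiral phosphoric acid-catalysed allylboration through closed chair (Zimmerman–Traxler) transition states, in which each E-allylic boronate adds through its γ-carbon to one molecule of aldehyde with the anisyl group equatorial, fixing the anti relation of C1/C2 and of C3/C4, while the acid, hydrogen-bonded to a boronate oxygen and to the formyl hydrogen, should direct both additions to the Si face of the aldehyde and thereby set 1S,2R in the first addition (which turns the pentadienyl boronate into the new E-allylic boronate 7) and 3R,4S in the second, the E-alkene of 7 exerting too little allylic strain for the resident centres to override the catalyst.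

Step 5
Reactants: 10 4-bromo-3,5-difluorophenol
Product: 11 5-(benzyloxy)-2-bromo-1,3-difluorobenzene
Conditions: BnBr, K2CO3, DMF, rt
Reagents that add atoms: benzyl bromide, BrCc1ccccc1
Why: Williamson ether synthesis (SN2 alkylation of the phenoxide); benzyl is chosen because it should survive alkoxide, palladium and OsO4 and leave by hydrogenolysis at the end.

Step 6
Reactants: 11 5-(benzyloxy)-2-bromo-1,3-difluorobenzene
Product: 12 5-(benzyloxy)-2-bromo-1-fluoro-3-methoxybenzene
Conditions: NaOMe (1.2 equiv), DMSO, 60 °C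
Reagents that add atoms: sodium methoxide, [Na+].[O-]C
Why: Nucleophilic aromatic substitution (SNAr, addition–elimination) of one fluoride, activated by the ortho bromine and the meta fluorine; the two fluorines of 11 are equivalent, so only one regioisomer can form, and the methoxy group that enters makes the ring less electrophilic, which should stop the reaction after one substitution.

Step 7
Reactants: 9 (1S,2R,3R,4S)-1,4-bis(4-methoxyphenyl)-2,3-divinylbutane-1,4-diol; 12 5-(benzyloxy)-2-bromo-1-fluoro-3-methoxybenzene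
Product: 14 (1S,2R,3R,4S)-1,4-bis[5-(benzyloxy)-2-bromo-3-methoxyphenoxy]-1,4-bis(4-methoxyphenyl)-2,3-divinylbutane, via disodium dialkoxide 13 (not isolated)
Conditions: NaH (2.4 equiv), THF, 0 °C → rt; then 12 (3 equiv), DMPU, 70 °C
Reagents that add atoms: 5-(benzyloxy)-2-bromo-1-fluoro-3-methoxybenzene (second equivalent of 12), COc1cc(OCc2ccccc2)cc(F)c1Br
Why: Twofold SNAr etherification in which each alkoxide oxygen of 13 attacks the fluorine-bearing carbon of one molecule of 12 (Meisenheimer intermediate stabilised inductively by the ortho bromine and the two meta alkoxy groups, fluoride leaving far faster than bromide), and since the carbinol C–O bonds are never broken all four stereocentres should be carried over with retention.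

Step 8
Reactants: 14 (1S,2R,3R,4S)-1,4-bis[5-(benzyloxy)-2-bromo-3-methoxyphenoxy]-1,4-bis(4-methoxyphenyl)-2,3-divinylbutane
Product: 15 (2S,2'S,3S,3'S)-7,7'-bis(benzyloxy)-5,5'-dimethoxy-2,2'-bis(4-methoxyphenyl)-4,4'-dimethylidene-3,3'-bichromane
Conditions: Pd[P(t-Bu)3]2 (10 mol %), Cy2NMe (4 equiv), 1,4-dioxane, 90 °C
Reagents that add atoms: none
Why: Zerovalent palladium inserts into each C4a–Br bond, the arylpalladium adds syn across the neighbouring vinyl group with the aryl carbon bonding to the internal alkene carbon (C4), and β-hydride elimination of the C4–H gives the exocyclic methylene while Cy2NMe takes up HBr; the second arm reacts in the same way. The closest known reaction type is the intramolecular Mizoroki–Heck cyclisation of 2-haloaryl homoallyl ethers to 4-methylenechromans. Each pyran ring (ring C of either flavan unit) closes in the 6-exo-trig mode, forming C4–C4a and C4''–C4a''. No stereocentre is created, and C2, C3, C3'' and C2'' are sp3 carbons with no adjacent carbonyl at this stage, so they should pass through unchanged. The step needs 6-exo over 7-endo insertion, which the O1–C2–C3 tether secures (the remote vinyl group would demand a seven-membered closure). It also needs the exocyclic alkene not to migrate to C3=C4, which the bulky P(t-Bu)3 ligand and the amine base should favour by removing the palladium hydride quickly.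

Step 9
Reactants: 15 (2S,2'S,3S,3'S)-7,7'-bis(benzyloxy)-5,5'-dimethoxy-2,2'-bis(4-methoxyphenyl)-4,4'-dimethylidene-3,3'-bichromane
Product: 16 (2S,2'S,3R,3'R)-7,7'-bis(benzyloxy)-5,5'-dimethoxy-2,2'-bis(4-methoxyphenyl)-[3,3'-bichromane]-4,4'-dione
Conditions: OsO4 (5 mol %), NaIO4 (8 equiv), 2,6-lutidine, dioxane/H2O (3:1), rt
Reagents that add atoms: osmium tetroxide, O=[Os](=O)(=O)=O; sodium periodate, [Na+].[O-]I(=O)(=O)=O
Why: Lemieux–Johnson oxidation: OsO4 dihydroxylates each electron-rich 1,1-disubstituted exocyclic alkene and NaIO4 cleaves the diol to the aryl ketone, while 2,6-lutidine buffers the medium so that the freshly unmasked β-aryloxy ketones should neither open nor epimerise at C3, where the trans-diequatorial arrangement is in any case the thermodynamically preferred one.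

Step 10
Reactants: 16 (2S,2'S,3R,3'R)-7,7'-bis(benzyloxy)-5,5'-dimethoxy-2,2'-bis(4-methoxyphenyl)-[3,3'-bichromane]-4,4'-dione
Product: 17 4',4''',5,5''-tetramethylchamaejasmin, (2S,2'S,3R,3'R)-7,7'-dihydroxy-5,5'-dimethoxy-2,2'-bis(4-methoxyphenyl)-[3,3'-bichromane]-4,4'-dione
Conditions: H2 (1 atm), Pd/C (10 %), EtOAc/THF, rt
Reagents that add atoms: none
Why: Hydrogenolysis of the two aryl benzyl ethers over Pd/C under neutral conditions at atmospheric pressure, under which the aryl ketones and the cyclic C2–O1 ether bonds are expected to persist.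

**Compound list**

1 | dimethyl (2E,4E)-hexa-2,4-dienedioate | COC(=O)/C=C/C=C/C(=O)OC | starting material
2 | (2E,4E)-hexa-2,4-diene-1,6-diol | OC/C=C/C=C/CO | intermediate
3 | (2E,4E)-hexa-2,4-diene-1,6-diyl diacetate | CC(=O)OC/C=C/C=C/COC(C)=O | intermediate
4 | bis(pinacolato)diboron | CC1(C)OB(B2OC(C)(C)C(C)(C)O2)OC1(C)C | starting material
5 | (2E,4E)-1,6-bis(4,4,5,5-tetramethyl-1,3,2-dioxaborolan-2-yl)hexa-2,4-diene | CC1(C)OB(C/C=C/C=C/CB2OC(C)(C)C(C)(C)O2)OC1(C)C | intermediate
6 | 4-methoxybenzaldehyde | COc1ccc(C=O)cc1 | starting material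
7 | 2-{(2E,4R,5S)-5-(4-methoxyphenyl)-5-[(4,4,5,5-tetramethyl-1,3,2-dioxaborolan-2-yl)oxy]-4-vinylpent-2-en-1-yl}-4,4,5,5-tetramethyl-1,3,2-dioxaborolane (mono-adduct) | COc1ccc([C@@H](OB2OC(C)(C)C(C)(C)O2)[C@H](C=C)/C=C/CB2OC(C)(C)C(C)(C)O2)cc1 | intermediate (not isolated)
8 | 2,2'-{[(1S,2R,3R,4S)-1,4-bis(4-methoxyphenyl)-2,3-divinylbutane-1,4-diyl]bis(oxy)}bis(4,4,5,5-tetramethyl-1,3,2-dioxaborolane) | COc1ccc([C@@H](OB2OC(C)(C)C(C)(C)O2)[C@H](C=C)[C@@H](C=C)[C@H](OB2OC(C)(C)C(C)(C)O2)c2ccc(OC)cc2)cc1 | intermediate (not isolated)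
9 | (1S,2R,3R,4S)-1,4-bis(4-methoxyphenyl)-2,3-divinylbutane-1,4-diol | COc1ccc([C@@H](O)[C@H](C=C)[C@@H](C=C)[C@H](O)c2ccc(OC)cc2)cc1 | intermediate
10 | 4-bromo-3,5-difluorophenol | Oc1cc(F)c(Br)c(F)c1 | starting material
11 | 5-(benzyloxy)-2-bromo-1,3-difluorobenzene | Fc1cc(OCc2ccccc2)cc(F)c1Br | intermediate
12 | 5-(benzyloxy)-2-bromo-1-fluoro-3-methoxybenzene | COc1cc(OCc2ccccc2)cc(F)c1Br | intermediate
13 | disodium (1S,2R,3R,4S)-1,4-bis(4-methoxyphenyl)-2,3-divinylbutane-1,4-diolate | COc1ccc([C@@H]([O-])[C@H](C=C)[C@@H](C=C)[C@H]([O-])c2ccc(OC)cc2)cc1.[Na+].[Na+] | intermediate (not isolated)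
14 | (1S,2R,3R,4S)-1,4-bis[5-(benzyloxy)-2-bromo-3-methoxyphenoxy]-1,4-bis(4-methoxyphenyl)-2,3-divinylbutane | COc1ccc([C@@H](Oc2cc(OCc3ccccc3)cc(OC)c2Br)[C@H](C=C)[C@@H](C=C)[C@H](Oc2cc(OCc3ccccc3)cc(OC)c2Br)c2ccc(OC)cc2)cc1 | intermediate
15 | (2S,2'S,3S,3'S)-7,7'-bis(benzyloxy)-5,5'-dimethoxy-2,2'-bis(4-methoxyphenyl)-4,4'-dimethylidene-3,3'-bichromane | COc1ccc([C@H]2Oc3cc(OCc4ccccc4)cc(OC)c3C(=C)[C@@H]2[C@H]2C(=C)c3c(OC)cc(OCc4ccccc4)cc3O[C@@H]2c2ccc(OC)cc2)cc1 | intermediate
16 | (2S,2'S,3R,3'R)-7,7'-bis(benzyloxy)-5,5'-dimethoxy-2,2'-bis(4-methoxyphenyl)-[3,3'-bichromane]-4,4'-dione | COc1ccc([C@H]2Oc3cc(OCc4ccccc4)cc(OC)c3C(=O)[C@@H]2[C@H]2C(=O)c3c(OC)cc(OCc4ccccc4)cc3O[C@@H]2c2ccc(OC)cc2)cc1 | intermediate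
17 | 4',4''',5,5''-tetramethylchamaejasmin, (2S,2'S,3R,3'R)-7,7'-dihydroxy-5,5'-dimethoxy-2,2'-bis(4-methoxyphenyl)-[3,3'-bichromane]-4,4'-dione | COc1ccc([C@H]2Oc3cc(O)cc(OC)c3C(=O)[C@@H]2[C@H]2C(=O)c3c(OC)cc(O)cc3O[C@@H]2c2ccc(OC)cc2)cc1 | target

**Step count.** Total: 10 steps. Longest linear sequence: 8 steps (steps 1–4 and 7–10); steps 5 and 6 form the arene branch.

**Steps most likely to fail**

Step 8. Oxidative addition into the doubly ortho-substituted, electron-rich C–Br bonds may be slow enough for hydrodebromination to compete. Alternatively, the palladium hydride may re-add to the new exocyclic alkene and move it to C3=C4, which would erase the C3 stereocentre. The fallback sets out from 14. Copper-catalysed aromatic halogen exchange (CuI, NaI, trans-N,N'-dimethylcyclohexane-1,2-diamine, dioxane, 110 °C) should give the bis(aryl iodide) (1S,2R,3R,4S)-1,4-bis[5-(benzyloxy)-2-iodo-3-methoxyphenoxy]-1,4-bis(4-methoxyphenyl)-2,3-divinylbutane F1. The more reactive iodide allows a silver-assisted cationic Heck cyclisation at lower temperature (Pd(OAc)2, PPh3, Ag2CO3, MeCN, 60 °C), in which halide abstraction keeps the hydride short-lived. This comes back to the route at 15.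

Step 7. Substitution at a fluoroarene that lacks a strong acceptor may be slow, so that the heated dialkoxide degrades by alkene migration, by benzylic epimerisation through reversible hydride transfer, by β-elimination of aryloxide from the mono-ether, or by closure of the mono-ether alkoxide onto the benzylic carbon with loss of aryloxide. The fallback sets out from 9 and uses a nitro-activated arene, so that the substitution runs near 0 °C, where these side processes should be slow. Commercial 3,5-difluoro-4-nitrophenol is benzylated (BnBr, K2CO3, DMF) to 5-(benzyloxy)-1,3-difluoro-2-nitrobenzene F2. One equivalent of NaOMe (THF/MeOH, −20 °C) should give 5-(benzyloxy)-1-fluoro-3-methoxy-2-nitrobenzene F3. The dialkoxide of 9 (NaH, THF, 0 °C → rt) should displace the activated fluoride of two molecules of F3 to give (1S,2R,3R,4S)-1,4-bis[5-(benzyloxy)-3-methoxy-2-nitrophenoxy]-1,4-bis(4-methoxyphenyl)-2,3-divinylbutane F4. Reduction with Fe powder and NH4Cl in EtOH/H2O at 70 °C, which leaves the alkenes and benzyl ethers alone, should give (1S,2R,3R,4S)-1,4-bis[2-amino-5-(benzyloxy)-3-methoxyphenoxy]-1,4-bis(4-methoxyphenyl)-2,3-divinylbutane F5. Sandmeyer bromination (t-BuONO, CuBr2 in large excess so that bromine transfer outruns cyclisation of the aryl radical, MeCN, 0 °C → rt) comes back to the route at 14.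

Step 4. The second addition may suffer from mismatched double stereodifferentiation, the resident C1/C2 centres opposing the catalyst. The electron-rich aldehyde may also react partly through the uncatalysed background pathway. Either process would erode the ratio of C2-symmetric to meso diol and the enantiopurity. The fallback sets out from 2 and changes the allyl metal and the mode of activation. MsCl, LiCl and 2,4,6-collidine in DMF at 0 °C should give (2E,4E)-1,6-dichlorohexa-2,4-diene F6. HSiCl3 with CuCl (cat.) and EtN(CHMe2)2 in Et2O should give (2E,4E)-hexa-2,4-diene-1,6-diylbis(trichlorosilane) F7. Allyltrichlorosilanes do not add to aldehydes without a Lewis base, so there is no background reaction. Addition of F7 to 6 (2.4 equiv) is catalysed by a chiral 2,2'-bipyrrolidine-derived bisphosphoramide with a pentamethylene tether (CH2Cl2, −78 °C), its enantiomer chosen for Si-face delivery. It proceeds through a closed chair at hexacoordinate silicon (E-alkene to anti product, γ-attack) and should give (1S,2R,3R,4S)-1,4-bis(4-methoxyphenyl)-1,4-bis[(trichlorosilyl)oxy]-2,3-divinylbutane F8. Aqueous NaHCO3 work-up hydrolyses F8 and comes back to the route at 9.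

**Further compounds**

F1 | step 8 | (1S,2R,3R,4S)-1,4-bis[5-(benzyloxy)-2-iodo-3-methoxyphenoxy]-1,4-bis(4-methoxyphenyl)-2,3-divinylbutane | COc1ccc([C@@H](Oc2cc(OCc3ccccc3)cc(OC)c2I)[C@H](C=C)[C@@H](C=C)[C@H](Oc2cc(OCc3ccccc3)cc(OC)c2I)c2ccc(OC)cc2)cc1
F2 | step 7 | 5-(benzyloxy)-1,3-difluoro-2-nitrobenzene | [O-][N+](=O)c1c(F)cc(OCc2ccccc2)cc1F
F3 | step 7 | 5-(benzyloxy)-1-fluoro-3-methoxy-2-nitrobenzene | COc1cc(OCc2ccccc2)cc(F)c1[N+](=O)[O-]
F4 | step 7 | (1S,2R,3R,4S)-1,4-bis[5-(benzyloxy)-3-methoxy-2-nitrophenoxy]-1,4-bis(4-methoxyphenyl)-2,3-divinylbutane | COc1ccc([C@@H](Oc2cc(OCc3ccccc3)cc(OC)c2[N+](=O)[O-])[C@H](C=C)[C@@H](C=C)[C@H](Oc2cc(OCc3ccccc3)cc(OC)c2[N+](=O)[O-])c2ccc(OC)cc2)cc1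
F5 | step 7 | (1S,2R,3R,4S)-1,4-bis[2-amino-5-(benzyloxy)-3-methoxyphenoxy]-1,4-bis(4-methoxyphenyl)-2,3-divinylbutane | COc1ccc([C@@H](Oc2cc(OCc3ccccc3)cc(OC)c2N)[C@H](C=C)[C@@H](C=C)[C@H](Oc2cc(OCc3ccccc3)cc(OC)c2N)c2ccc(OC)cc2)cc1
F6 | step 4 | (2E,4E)-1,6-dichlorohexa-2,4-diene | ClC/C=C/C=C/CCl
F7 | step 4 | (2E,4E)-hexa-2,4-diene-1,6-diylbis(trichlorosilane) | Cl[Si](Cl)(Cl)C/C=C/C=C/C[Si](Cl)(Cl)Cl
F8 | step 4 | (1S,2R,3R,4S)-1,4-bis(4-methoxyphenyl)-1,4-bis[(trichlorosilyl)oxy]-2,3-divinylbutane | COc1ccc([C@@H](O[Si](Cl)(Cl)Cl)[C@H](C=C)[C@@H](C=C)[C@H](O[Si](Cl)(Cl)Cl)c2ccc(OC)cc2)cc1
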